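The route rests on the fact that the angular methyl C14 on quaternary C10 lies cis to the C3 oxygen and beside the C4=C5 olefin of ring A. C14 is therefore delivered as a methylene group: the zinc alkoxide of a 3β-hydroxy-Δ5(10)-octalin hands CH2 to the β face of the ring-fusion olefin, forming C10–C14 and C5–C14 and fixing C10 in one operation; oxidation at C3 and acid then cleave C5–C14 to give the methyl and the C4=C5 olefin. The precursor, a 4-methyl-Δ5(10)-octalin-3β-ol with a C8 dioxolane, comes from 6-methoxy-2-tetralone by Birch reduction, methylation, hindered-hydride reduction and lipase resolution. Ring B is completed through a cis-fused 8β,12-lactone.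

Key step: step 6

Remark: eudesmane numbering is used for all bicyclic compounds (ring A = C1–C5 and C10, ring B = C5–C10, C14 = methyl on C10, C15 = methyl on C4, C11–C13 = side chain on C7); β is the face of C14, and intermediates lacking C11–C13 are named as octalins (they are 11,12,13-nor- or 11,12,13,14-nor-eudesmanes).
Remark: the substrate of step 6 carries the C4 methyl cis to the 3β-hydroxyl (4β), because hindered-hydride reduction gives this epimer selectively; C4 becomes sp2 in step 8, so its configuration does not reach the target.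
Remark: the lipase of step 5 is assumed to acylate the (3R) alcohol, as is usual for secondary alcohols whose larger substituent has CIP priority.

Step 1
Reactants: 1 6-methoxy-2-tetralone; 2 ethylene glycol
Product: 3 6-methoxy-2-tetralone ethylene ketal (6'-methoxy-3',4'-dihydro-1'H-spiro[1,3-dioxolane-2,2'-naphthalene])
Conditions: p-toluenesulfonic acid (cat.), benzene, reflux, Dean–Stark trap
Reagents that add atoms: none
Why: Acid-catalysed ketalisation with azeotropic removal of water turns the ketone (the future C8 carbonyl) into a dioxolane that withstands dissolving metal, strong base and zinc carbenoids.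

Step 2
Reactants: 3 6-methoxy-2-tetralone ethylene ketal
Product: 5 8,8-ethylenedioxy-Δ5(10)-octalin-3-one (achiral β,γ-unsaturated ketone), via methyl enol ether diene 4 (not isolated)
Conditions: Li, NH3(l), THF, t-BuOH, −78 → −33 °C; then oxalic acid, MeOH/H2O, rt
Reagents that add atoms: water, O
Why: Birch reduction adds hydrogen at the ring carbons ortho and meta to the methoxy group (C4 and C1), leaving the enol ether and the tetrasubstituted C5=C10 olefin as with 6-methoxytetralin-type arenes, and oxalic acid then hydrolyses the enol ether much faster than the dioxolane without moving the olefin into conjugation.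

Step 3
Reactants: 5 8,8-ethylenedioxy-Δ5(10)-octalin-3-one
Product: 7 racemic 8,8-ethylenedioxy-4-methyl-Δ5(10)-octalin-3-one, via lithium dienolate 6 (not isolated)
Conditions: LiN(i-Pr)2, THF, −78 °C; then MeI, −78 → −40 °C; cold aq. NH4Cl
Reagents that add atoms: iodomethane, CI
Why: Enolate alkylation in which deprotonation occurs at C4, activated by both the carbonyl group and the olefin (as at C1 of 2-tetralone), and the extended enolate is methylated at its α carbon so that the olefin stays at C5=C10; C4 is formed racemic.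

Step 4
Reactants: 7 racemic 8,8-ethylenedioxy-4-methyl-Δ5(10)-octalin-3-one
Product: 8 racemic cis-8,8-ethylenedioxy-4-methyl-Δ5(10)-octalin-3-ol (3-OH and 4-CH3 cis, (3R*,4S*))
Conditions: LiBH(s-Bu)3, THF, −78 °C; then H2O
Reagents that add atoms: none
Why: Hindered trialkylborohydride reduction, in which the bulky hydride attacks the carbonyl face away from the adjacent C4 methyl as with 2-methylcyclohexanone, should set C3 cis to C4 and give mainly the cis alcohol as a racemate.

Step 5
Reactants: 8 racemic cis-8,8-ethylenedioxy-4-methyl-Δ5(10)-octalin-3-ol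
Product: 9 (3S,4R)-8,8-ethylenedioxy-4-methyl-Δ5(10)-octalin-3-ol (3β-OH, 4β-CH3; an 11,12,13,14-tetranoreudesm-5(10)-en-3β-ol)
Conditions: immobilised Candida antarctica lipase B, vinyl acetate, t-BuOMe, 30 °C, stopped just past half conversion; chromatography
Reagents that add atoms: none
Why: Enzymatic kinetic resolution by lipase-catalysed transesterification, in which the (3R) enantiomer should be acetylated following the empirical rule for lipases, so that the unreacted (3S,4R) alcohol is recovered enantiomerically enriched and separated from the acetate.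

Step 6
Reactants: 9 (3S,4R)-8,8-ethylenedioxy-4-methyl-Δ5(10)-octalin-3-ol
Product: 11 8,8-ethylenedioxy-4β-methyl-5β,14-cyclo-octalin-3β-ol (C14 methylene bridging C5 and C10 on the β face; an 11,12,13-trinor-5β,14-cycloeudesman-3β-ol), via ethylzinc alkoxide 10 (not isolated)
Conditions: ZnEt2, CH2I2, CH2Cl2, −10 °C → rt
Reagents that add atoms: diiodomethane, ICI
Why: Simmons–Smith cyclopropanation in its diethylzinc form: ZnEt2 turns the 3β-hydroxyl into an ethylzinc alkoxide and forms with CH2I2 an iodomethylzinc carbenoid, which is held at the alkoxide oxygen and transfers CH2 to C5=C10 through a concerted butterfly-type transition state. The closest known reaction type is the hydroxyl-directed methylenation of homoallylic cyclohexenols, including the ring-fusion 5(10)-olefins of 19-nor steroid 3-ols. The cyclopropane C5–C10–C14 closes by a one-step suprafacial [2+1] addition, so C10–C14 and C5–C14 form on the same face and the three-membered ring is necessarily cis-fused to rings A and B. C5 and C10 are set together by the face of delivery, which is controlled by the C3 carbinol stereocentre (3S, β). The step needs β-face selectivity, which is secured because the covalently bound, axial 3β-O–Zn group reaches only the β face and accelerates the otherwise sluggish tetrasubstituted olefin, outweighing weak coordination by the dioxolane oxygens, while the cis C4 methyl lies pseudo-equatorial in the reacting half-chair, out of the path of the carbenoid.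

Step 7
Reactants: 11 8,8-ethylenedioxy-4β-methyl-5β,14-cyclo-octalin-3β-ol
Product: 12 8,8-ethylenedioxy-4β-methyl-5β,14-cyclo-octalin-3-one (β,γ-cyclopropyl ketone)
Conditions: Dess–Martin periodinane, pyridine, CH2Cl2, 0 °C → rt
Reagents that add atoms: none
Why: Dess–Martin oxidation of the secondary alcohol under near-neutral conditions leaves the cyclopropane and the dioxolane untouched.

Step 8
Reactants: 12 8,8-ethylenedioxy-4β-methyl-5β,14-cyclo-octalin-3-one
Product: 13 8,8-ethylenedioxy-4,10β-dimethyl-Δ4-octalin-3-one (11,12,13-trinoreudesm-4-en-3-one 8-ketal)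
Conditions: anhydrous p-toluenesulfonic acid (0.2 equiv), benzene, 80 °C
Reagents that add atoms: none
Why: Acid-catalysed homoconjugate opening of a β,γ-cyclopropyl ketone, in which the C3 enol formed toward C4 overlaps with the exocyclic C5–C14 bond and not with the in-ring C5–C10 bond, so protonation at C14 cleaves C5–C14 to give the 10β-methyl-4-en-3-one with C10 unchanged, while the absence of water spares the dioxolane.

Step 9
Reactants: 13 8,8-ethylenedioxy-4,10β-dimethyl-Δ4-octalin-3-one
Product: 14 8,8-ethylenedioxy-4,10β-dimethyl-Δ4-octalin-3β-ol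
Conditions: NaBH4, CeCl3·7H2O, MeOH, −78 → 0 °C
Reagents that add atoms: none
Why: Luche reduction, in which 1,2-addition of hydride from the α face, away from the axial C14 methyl, should give the pseudo-equatorial 3β (3S) alcohol as with steroidal 4-en-3-ones.

Step 10
Reactants: 14 8,8-ethylenedioxy-4,10β-dimethyl-Δ4-octalin-3β-ol
Product: 15 3β-(tert-butyldimethylsilyloxy)-8,8-ethylenedioxy-4,10β-dimethyl-Δ4-octalin
Conditions: t-BuMe2SiCl, imidazole, DMF, rt
Reagents that add atoms: tert-butyldimethylsilyl chloride, CC(C)(C)[Si](C)(C)Cl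
Why: Silyl ether protection of the allylic alcohol masks O3 through the enolate and saponification steps that a propanoate would not survive.

Step 11
Reactants: 15 3β-(tert-butyldimethylsilyloxy)-8,8-ethylenedioxy-4,10β-dimethyl-Δ4-octalin
Product: 16 3β-(tert-butyldimethylsilyloxy)-4,10β-dimethyl-Δ4-octalin-8-one
Conditions: pyridinium p-toluenesulfonate, acetone/H2O, 55 °C
Reagents that add atoms: water, O
Why: Mild acid-catalysed acetal hydrolysis frees the C8 ketone while the silyl ether and the allylic C–O bond are left intact.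

Step 12
Reactants: 16 3β-(tert-butyldimethylsilyloxy)-4,10β-dimethyl-Δ4-octalin-8-one; 17 methyl bromoacetate
Product: 20 methyl 2-[3β-(tert-butyldimethylsilyloxy)-4,10β-dimethyl-8-oxo-Δ4-octalin-7β-yl]acetate, via lithium enolate 18 (not isolated), via 7α-epimeric keto ester 19 (not isolated)
Conditions: LiN(i-Pr)2, THF, −78 °C; then 17, DMPU, −78 → −20 °C; then NaOMe (cat.), MeOH, rt
Reagents that add atoms: none
Why: Kinetic enolate alkylation, in which LiN(i-Pr)2 removes a proton from C7 and not from C9 (neopentyl, next to quaternary C10), followed by methoxide equilibration of the epimerisable C7 centre to the equatorial 7β position on the face of C14.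

Step 13
Reactants: 20 methyl 2-[3β-(tert-butyldimethylsilyloxy)-4,10β-dimethyl-8-oxo-Δ4-octalin-7β-yl]acetate
Product: 22 3β-(tert-butyldimethylsilyloxy)-13-noreudesm-4-en-8β,12-olide (cis-fused γ-lactone, 7α-H, 8α-H), via lithium alkoxide 21 (not isolated)
Conditions: LiBH(s-Bu)3, THF, −78 °C → rt; then H2O
Reagents that add atoms: none
Why: Trialkylborohydride reduction with lactonisation, in which hydride comes from the α face opposite the syn-axial C14 methyl to give the axial 8β alkoxide, which is cis to the 7β acetate chain and closes the γ-lactone by 5-exo-trig acyl substitution.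

Step 14
Reactants: 22 3β-(tert-butyldimethylsilyloxy)-13-noreudesm-4-en-8β,12-olide
Product: 26 3β-(tert-butyldimethylsilyloxy)eudesma-4,11(13)-dien-8β,12-olide (α-methylene lactone), via lactone enolate 23 (not isolated), via Mannich base 24 (not isolated), via trimethylammonium iodide 25 (not isolated)
Conditions: LiN(i-Pr)2, THF, −78 °C; CH2=NMe2+ I−, −78 °C → rt; then MeI, MeOH, rt; then NaHCO3, EtOAc/H2O
Reagents that add atoms: dimethylmethylideneammonium iodide, C=[N+](C)C.[I-]
Why: Mannich-type α-methylenation of the lactone enolate, followed by quaternisation and base-induced elimination of trimethylamine, installs C13, and the C11 stereocentre formed on the way is removed in the elimination.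

Step 15
Reactants: 26 3β-(tert-butyldimethylsilyloxy)eudesma-4,11(13)-dien-8β,12-olide
Product: 28 methyl 3β-(tert-butyldimethylsilyloxy)-8β-hydroxyeudesma-4,11(13)-dien-12-oate, via potassium carboxylate 27 (not isolated)
Conditions: KOH (1.05 equiv), THF/H2O, 0 °C → rt; evaporate; then MeI, DMF, rt
Reagents that add atoms: potassium hydroxide, [K+].[OH-]; iodomethane, CI
Why: Saponification of the lactone followed by SN2 O-methylation of the carboxylate gives the open hydroxy ester without acid, which would favour re-closure, and stoichiometric hydroxide in the absence of methanol limits conjugate addition at C13.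

Step 16
Reactants: 28 methyl 3β-(tert-butyldimethylsilyloxy)-8β-hydroxyeudesma-4,11(13)-dien-12-oate (used crude, at once)
Product: 29 methyl 8β-acetoxy-3β-(tert-butyldimethylsilyloxy)eudesma-4,11(13)-dien-12-oate
Conditions: Ac2O, Et3N, 4-(dimethylamino)pyridine, CH2Cl2, rt
Reagents that add atoms: acetic anhydride, CC(=O)OC(C)=O
Why: Nucleophile-catalysed acylation of the axial 8β hydroxyl traps it as the acetate before it can close back onto the C12 ester.

Step 17
Reactants: 29 methyl 8β-acetoxy-3β-(tert-butyldimethylsilyloxy)eudesma-4,11(13)-dien-12-oate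
Product: 30 methyl 8β-acetoxy-3β-hydroxyeudesma-4,11(13)-dien-12-oate
Conditions: HF·pyridine, pyridine, THF, 0 °C → rt
Reagents that add atoms: none
Why: Fluoride-mediated desilylation under buffered conditions removes the silyl ether without touching the acetate, the methyl ester or the acrylate.

Step 18
Reactants: 30 methyl 8β-acetoxy-3β-hydroxyeudesma-4,11(13)-dien-12-oate
Product: 31 methyl 8β-acetoxy-3β-propanoyloxyeudesma-4,11(13)-dien-12-oate, (3S,7R,8R,10R), CNP0198123.1
Conditions: (EtCO)2O, Et3N, 4-(dimethylamino)pyridine, CH2Cl2, 0 °C → rt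
Reagents that add atoms: propanoic anhydride, CCC(=O)OC(=O)CC
Why: Nucleophile-catalysed acylation of the 3β allylic alcohol with propanoic anhydride completes the target with C3, C7, C8 and C10 unchanged.

Compound list
1 | 6-methoxy-2-tetralone (6-methoxy-3,4-dihydronaphthalen-2(1H)-one) | COc1ccc2CC(=O)CCc2c1 | starting material
2 | ethylene glycol | OCCO | starting material
3 | 6-methoxy-2-tetralone ethylene ketal | COc1ccc2CC3(CCc2c1)OCCO3 | intermediate
4 | 3-methoxy-8,8-ethylenedioxy-octalin-2,5(10)-diene (methyl enol ether diene; not isolated) | COC1=CCC2=C(C1)CCC1(C2)OCCO1 | intermediate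
5 | 8,8-ethylenedioxy-Δ5(10)-octalin-3-one | O=C1CCC2=C(C1)CCC1(C2)OCCO1 | intermediate
6 | lithium 3,5(10)-dienolate of 5 (not isolated) | [Li+].[O-]C1=CC2=C(CC1)CC1(CC2)OCCO1 | intermediate
7 | racemic 8,8-ethylenedioxy-4-methyl-Δ5(10)-octalin-3-one | CC1C(=O)CCC2=C1CCC1(C2)OCCO1 | intermediate
8 | racemic cis-(3R*,4S*)-8,8-ethylenedioxy-4-methyl-Δ5(10)-octalin-3-ol (both enantiomers shown) | C[C@H]1[C@@H](O)CCC2=C1CCC1(C2)OCCO1.C[C@@H]1[C@H](O)CCC2=C1CCC1(C2)OCCO1 | intermediate
9 | (3S,4R)-8,8-ethylenedioxy-4-methyl-Δ5(10)-octalin-3-ol (3β-OH, 4β-CH3) | C[C@H]1[C@@H](O)CCC2=C1CCC1(C2)OCCO1 | intermediate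
10 | ethylzinc alkoxide of 9 (not isolated) | C[C@H]1[C@@H](O[Zn]CC)CCC2=C1CCC1(C2)OCCO1 | intermediate
11 | 8,8-ethylenedioxy-4β-methyl-5β,14-cyclo-octalin-3β-ol | C[C@H]1[C@@H](O)CC[C@@]23C[C@@]12CCC1(C3)OCCO1 | intermediate
12 | 8,8-ethylenedioxy-4β-methyl-5β,14-cyclo-octalin-3-one | C[C@H]1C(=O)CC[C@@]23C[C@@]12CCC1(C3)OCCO1 | intermediate
13 | 8,8-ethylenedioxy-4,10β-dimethyl-Δ4-octalin-3-one | C1CC2=C(C)C(=O)CC[C@]2(C)CC13OCCO3 | intermediate
14 | 8,8-ethylenedioxy-4,10β-dimethyl-Δ4-octalin-3β-ol | C1CC2=C(C)[C@@H](O)CC[C@]2(C)CC13OCCO3 | intermediate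
15 | 3β-(tert-butyldimethylsilyloxy)-8,8-ethylenedioxy-4,10β-dimethyl-Δ4-octalin | C1CC2=C(C)[C@@H](O[Si](C)(C)C(C)(C)C)CC[C@]2(C)CC13OCCO3 | intermediate
16 | 3β-(tert-butyldimethylsilyloxy)-4,10β-dimethyl-Δ4-octalin-8-one | O=C1CCC2=C(C)[C@@H](O[Si](C)(C)C(C)(C)C)CC[C@]2(C)C1 | intermediate
17 | methyl bromoacetate | COC(=O)CBr | starting material
18 | lithium Δ7-enolate of 16 (not isolated) | [Li+].[O-]C1=CCC2=C(C)[C@@H](O[Si](C)(C)C(C)(C)C)CC[C@]2(C)C1 | intermediate
19 | methyl 2-[3β-(tert-butyldimethylsilyloxy)-4,10β-dimethyl-8-oxo-Δ4-octalin-7α-yl]acetate (not isolated) | COC(=O)C[C@@H]1CC2=C(C)[C@@H](O[Si](C)(C)C(C)(C)C)CC[C@]2(C)CC1=O | intermediate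
20 | methyl 2-[3β-(tert-butyldimethylsilyloxy)-4,10β-dimethyl-8-oxo-Δ4-octalin-7β-yl]acetate | COC(=O)C[C@H]1CC2=C(C)[C@@H](O[Si](C)(C)C(C)(C)C)CC[C@]2(C)CC1=O | intermediate
21 | lithium 8β-alkoxide of the hydroxy ester from 20 (not isolated) | COC(=O)C[C@H]1CC2=C(C)[C@@H](O[Si](C)(C)C(C)(C)C)CC[C@]2(C)C[C@H]1[O-].[Li+] | intermediate
22 | 3β-(tert-butyldimethylsilyloxy)-13-noreudesm-4-en-8β,12-olide | O=C3C[C@H]1CC2=C(C)[C@@H](O[Si](C)(C)C(C)(C)C)CC[C@]2(C)C[C@H]1O3 | intermediate
23 | lithium enolate of lactone 22 (not isolated) | [Li+].[O-]C3=C[C@H]1CC2=C(C)[C@@H](O[Si](C)(C)C(C)(C)C)CC[C@]2(C)C[C@H]1O3 | intermediate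
24 | 13-(dimethylamino) adduct of the lactone, C11 epimer mixture (Mannich base; not isolated) | CN(C)CC3[C@H]1CC2=C(C)[C@@H](O[Si](C)(C)C(C)(C)C)CC[C@]2(C)C[C@H]1OC3=O | intermediate
25 | trimethylammonium iodide of 24 (not isolated) | C[N+](C)(C)CC3[C@H]1CC2=C(C)[C@@H](O[Si](C)(C)C(C)(C)C)CC[C@]2(C)C[C@H]1OC3=O.[I-] | intermediate
26 | 3β-(tert-butyldimethylsilyloxy)eudesma-4,11(13)-dien-8β,12-olide | C=C3[C@H]1CC2=C(C)[C@@H](O[Si](C)(C)C(C)(C)C)CC[C@]2(C)C[C@H]1OC3=O | intermediate
27 | potassium 3β-(tert-butyldimethylsilyloxy)-8β-hydroxyeudesma-4,11(13)-dien-12-oate (not isolated) | C=C(C(=O)[O-])[C@H]1CC2=C(C)[C@@H](O[Si](C)(C)C(C)(C)C)CC[C@]2(C)C[C@H]1O.[K+] | intermediate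
28 | methyl 3β-(tert-butyldimethylsilyloxy)-8β-hydroxyeudesma-4,11(13)-dien-12-oate | C=C(C(=O)OC)[C@H]1CC2=C(C)[C@@H](O[Si](C)(C)C(C)(C)C)CC[C@]2(C)C[C@H]1O | intermediate
29 | methyl 8β-acetoxy-3β-(tert-butyldimethylsilyloxy)eudesma-4,11(13)-dien-12-oate | C=C(C(=O)OC)[C@H]1CC2=C(C)[C@@H](O[Si](C)(C)C(C)(C)C)CC[C@]2(C)C[C@H]1OC(C)=O | intermediate
30 | methyl 8β-acetoxy-3β-hydroxyeudesma-4,11(13)-dien-12-oate | C=C(C(=O)OC)[C@H]1CC2=C(C)[C@@H](O)CC[C@]2(C)C[C@H]1OC(C)=O | intermediate
31 | methyl 8β-acetoxy-3β-propanoyloxyeudesma-4,11(13)-dien-12-oate, (3S,7R,8R,10R) | C=C(C(=O)OC)[C@H]1CC2=C(C)[C@@H](OC(=O)CC)CC[C@]2(C)C[C@H]1OC(C)=O | target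

Total step count: 18. Longest linear sequence: 18 steps (1 → 31).

Steps most likely to fail

Step 6. Methylene delivery may be slow or not face-selective, because the cis C4 methyl crowds the β face or zinc bound at a dioxolane oxygen delivers to the α face. The fallback moves the C4 methyl to the α face. Setting out from racemic cis alcohol 8, Mitsunobu inversion at C3 (4-nitrobenzoic acid, PPh3, DIAD, THF) should give the racemic trans 4-nitrobenzoate F1, and methanolysis (K2CO3, MeOH) the racemic trans alcohol F2. The lipase resolution of step 5 then leaves the (3S,4S) alcohol F3 (3β-OH, 4α-CH3). Directed cyclopropanation as in step 6 gives the 4α-methyl cyclopropyl carbinol F4, and Dess–Martin oxidation the 4α-methyl cyclopropyl ketone F5. Acid opening of F5 under the conditions of step 8 erases C4 and comes back to the route at 13.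

Step 8. The acid needed for ring opening may hydrolyse or shift the dioxolane, or the opening may stall under anhydrous conditions. The fallback accepts loss of the ketal and restores it afterwards. Setting out from 12, aqueous HCl in THF at 50 °C opens the cyclopropane and hydrolyses the ketal to the enedione F6. The saturated C8 ketone is then ketalised selectively with 1,2-bis(trimethylsilyloxy)ethane and catalytic Me3SiOTf in CH2Cl2 at −78 °C, conditions that leave the conjugated, tetrasubstituted C3 enone alone, and the route is rejoined at 13.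

Step 15. The γ-hydroxy ester may close back to the lactone during methylation or handling, and hydroxide may add in conjugate fashion to C13. The fallback passes through the alcohol oxidation level at C12, so that a free 8-hydroxyl never sits beside a C12 acyl group. Setting out from 26, i-Bu2AlH (CH2Cl2, −78 → 0 °C) reduces the lactone to the 8β,12-diol F7. Et3SiCl and imidazole at −40 °C silylate the primary allylic hydroxyl to give the 12-triethylsilyl ether F8, and Ac2O with 4-(dimethylamino)pyridine gives its 8β-acetate F9. Pyridinium p-toluenesulfonate in MeOH removes the primary silyl group to give the 12-hydroxy 8β-acetate F10. MnO2 gives the enal F11, NaClO2/NaH2PO4/2-methyl-2-butene gives the acrylic acid F12, and Me3SiCHN2 in MeOH/toluene gives the methyl ester, which is 29.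

Further compounds
F1 | step 6 | racemic trans-(3R*,4R*)-8,8-ethylenedioxy-4-methyl-Δ5(10)-octalin-3-yl 4-nitrobenzoate (both enantiomers shown) | C[C@@H]1[C@@H](OC(=O)c2ccc(cc2)[N+](=O)[O-])CCC2=C1CCC1(C2)OCCO1.C[C@H]1[C@H](OC(=O)c2ccc(cc2)[N+](=O)[O-])CCC2=C1CCC1(C2)OCCO1
F2 | step 6 | racemic trans-(3R*,4R*)-8,8-ethylenedioxy-4-methyl-Δ5(10)-octalin-3-ol (both enantiomers shown) | C[C@@H]1[C@@H](O)CCC2=C1CCC1(C2)OCCO1.C[C@H]1[C@H](O)CCC2=C1CCC1(C2)OCCO1
F3 | step 6 | (3S,4S)-8,8-ethylenedioxy-4-methyl-Δ5(10)-octalin-3-ol (3β-OH, 4α-CH3) | C[C@@H]1[C@@H](O)CCC2=C1CCC1(C2)OCCO1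
F4 | step 6 | 8,8-ethylenedioxy-4α-methyl-5β,14-cyclo-octalin-3β-ol | C[C@@H]1[C@@H](O)CC[C@@]23C[C@@]12CCC1(C3)OCCO1
F5 | step 6 | 8,8-ethylenedioxy-4α-methyl-5β,14-cyclo-octalin-3-one | C[C@@H]1C(=O)CC[C@@]23C[C@@]12CCC1(C3)OCCO1
F6 | step 8 | 4,10β-dimethyl-Δ4-octalin-3,8-dione | C1CC2=C(C)C(=O)CC[C@]2(C)CC1=O
F7 | step 15 | 3β-(tert-butyldimethylsilyloxy)eudesma-4,11(13)-diene-8β,12-diol | C=C(CO)[C@H]1CC2=C(C)[C@@H](O[Si](C)(C)C(C)(C)C)CC[C@]2(C)C[C@H]1O
F8 | step 15 | 3β-(tert-butyldimethylsilyloxy)-12-(triethylsilyloxy)eudesma-4,11(13)-dien-8β-ol | C=C(CO[Si](CC)(CC)CC)[C@H]1CC2=C(C)[C@@H](O[Si](C)(C)C(C)(C)C)CC[C@]2(C)C[C@H]1O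
F9 | step 15 | 3β-(tert-butyldimethylsilyloxy)-12-(triethylsilyloxy)eudesma-4,11(13)-dien-8β-yl acetate | C=C(CO[Si](CC)(CC)CC)[C@H]1CC2=C(C)[C@@H](O[Si](C)(C)C(C)(C)C)CC[C@]2(C)C[C@H]1OC(C)=O
F10 | step 15 | 3β-(tert-butyldimethylsilyloxy)-12-hydroxyeudesma-4,11(13)-dien-8β-yl acetate | C=C(CO)[C@H]1CC2=C(C)[C@@H](O[Si](C)(C)C(C)(C)C)CC[C@]2(C)C[C@H]1OC(C)=O
F11 | step 15 | 8β-acetoxy-3β-(tert-butyldimethylsilyloxy)eudesma-4,11(13)-dien-12-al | C=C(C=O)[C@H]1CC2=C(C)[C@@H](O[Si](C)(C)C(C)(C)C)CC[C@]2(C)C[C@H]1OC(C)=O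
F12 | step 15 | 8β-acetoxy-3β-(tert-butyldimethylsilyloxy)eudesma-4,11(13)-dien-12-oic acid | C=C(C(=O)O)[C@H]1CC2=C(C)[C@@H](O[Si](C)(C)C(C)(C)C)CC[C@]2(C)C[C@H]1OC(C)=O
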